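**Retrosynthetic overview**

1. Last disconnection: the C5–CH2 bond of the diarylmethane, giving lactone 13 (nucleophilic at C5, its only free ring carbon) and the o-quinone methide from 6-(hydroxymethyl)eugenin 17.
2. Key disconnection: the O–C(=O) unit of the lactone ring is carbon dioxide, which is joined in one operation to C8a (C–C bond) and to C3 (C–O bond, with inversion) of resorcinol mesylate 10.
3. Enabling feature: in 10 the ring carbon C8a–H is ortho to the C8 phenol oxygen and para to the C6 phenol oxygen (the Kolbe–Schmitt position), and the chain C8a–C4a–C4–C3 puts the new carboxylate in reach of C3 for a six-membered closure. The 2-methyl-5-alkylresorcinol ring has mirror symmetry, so its two free CH positions are equivalent: one takes CO2, the other (C5) later takes the chromonylmethyl group.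
4. Compound 10 comes from 2,6-dimethoxytoluene (C–H borylation/bromination) and (S)-propylene oxide; 17 comes from noreugenin by O-methylation, C6 iodination and hydroxymethylation.
5. Ring order: resorcinol ring (bought), then lactone ring (step 7); chromone bicycle (bought); the two halves are joined last (step 11).

Key step: step 7

Remark: positions are numbered as in isochroman-1-one (C1 carbonyl, O2, C3, C4, C4a, C5 to C8, C8a) and 4H-chromen-4-one; the configuration read from the SMILES is (3R); noreugenin is taken as a purchasable starting material.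

**Route**

Step 1
Reactants: 1 2,6-dimethoxytoluene
Product: 3 5-bromo-1,3-dimethoxy-2-methylbenzene, via arylboronate 2 (not isolated)
Conditions: [Ir(OMe)(cod)]2 (1.5 mol %), 4,4'-di-tert-butyl-2,2'-bipyridine (3 mol %), B2pin2 (1 equiv), THF, 80 °C; evaporate; CuBr2 (3.5 equiv), MeOH/H2O 1:1, 80 °C
Reagents that add atoms: bis(pinacolato)diboron CC1(C)OB(OC1(C)C)B1OC(C)(C)C(C)(C)O1 (boryl group of 2 only); CuBr2 [Cu+2].[Br-].[Br-] (bromine of 3)
Why: sterically controlled iridium-catalysed C–H borylation should take the only ring C–H that has no ortho substituent (para to the methyl group), and CuBr2 should then replace boron by bromine at the same carbon (ipso bromodeboronation).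

Step 2
Reactants: 3 5-bromo-1,3-dimethoxy-2-methylbenzene
Product: 4 5-bromo-2-methylbenzene-1,3-diol
Conditions: BBr3 (2.5 equiv), CH2Cl2, −78 °C to rt; then H2O
Reagents that add atoms: none
Why: Lewis-acid cleavage of aryl methyl ethers by BBr3 is routine and the aryl bromide is inert to it.

Step 3
Reactants: 4 5-bromo-2-methylbenzene-1,3-diol
Product: 5 1,3-bis(benzyloxy)-5-bromo-2-methylbenzene
Conditions: BnBr (2.2 equiv), K2CO3, DMF, 60 °C
Reagents that add atoms: benzyl bromide BrCc1ccccc1
Why: Williamson ether synthesis; benzyl is chosen because it survives the Grignard step and later leaves by hydrogenolysis, which does not touch an alkyl sulfonate.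

Step 4
Reactants: 5 1,3-bis(benzyloxy)-5-bromo-2-methylbenzene; 6 (S)-propylene oxide
Product: 8 (2S)-1-[3,5-bis(benzyloxy)-4-methylphenyl]propan-2-ol, via Grignard reagent 7 (not isolated)
Conditions: Mg, THF, reflux; then CuI (10 mol %), 6 (1.3 equiv), −30 to 0 °C; then 1 M HCl
Reagents that add atoms: magnesium [Mg] (metal of 7 only)
Why: copper-catalysed Grignard opening of a terminal epoxide occurs by SN2 attack at the CH2 carbon, so the stereocentre of 6 is not touched and the (S)-carbinol should result.

Step 5
Reactants: 8 (2S)-1-[3,5-bis(benzyloxy)-4-methylphenyl]propan-2-ol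
Product: 9 (2S)-1-[3,5-bis(benzyloxy)-4-methylphenyl]propan-2-yl methanesulfonate
Conditions: MsCl, Et3N, CH2Cl2, 0 °C
Reagents that add atoms: methanesulfonyl chloride CS(=O)(=O)Cl
Why: O-sulfonylation forms the O–S bond only, so the configuration at the carbinol carbon is retained.

Step 6
Reactants: 9 (2S)-1-[3,5-bis(benzyloxy)-4-methylphenyl]propan-2-yl methanesulfonate
Product: 10 (2S)-1-(3,5-dihydroxy-4-methylphenyl)propan-2-yl methanesulfonate
Conditions: H2 (1 atm), Pd/C (10 wt %), EtOAc, rt; used at once
Reagents that add atoms: none
Why: hydrogenolysis of aryl benzyl ethers is neutral and leaves a non-benzylic secondary mesylate intact; the freed phenols are meta to the side chain and cannot cyclise onto it.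

Step 7
Reactants: 10 (2S)-1-(3,5-dihydroxy-4-methylphenyl)propan-2-yl methanesulfonate; 11 carbon dioxide
Product: 13 (3R)-6,8-dihydroxy-3,7-dimethylisochroman-1-one, via carboxylate 12 (not isolated)
Conditions: CO2 (1 atm), DBU (3 equiv), dry MeCN, 30 °C, then 60 °C; 1 M HCl work-up
Reagents that add atoms: none
Why: Proposed new method: DBU forms the resorcinol monophenoxide of 10, which attacks CO2 through the ring carbon that is ortho to one phenol oxygen and para to the other (reversible Kolbe–Schmitt C-carboxylation), and the resulting DBU-H+ carboxylate 12 then displaces the secondary mesylate at C3 intramolecularly, which drains the carboxylation equilibrium. The closest known reaction types are the DBU/CO2 Kolbe–Schmitt carboxylation of resorcinols at ambient pressure and the SN2 lactonisation of sulfonyloxy or halo carboxylates; running both in one flask on a phenol that carries its own electrophile is the untested part. The lactone ring closes in the 6-exo-tet mode (carboxylate oxygen onto C3, leaving group outside the ring). The only stereocentre, C3, is set by inversion of the (S)-mesylate, whose configuration comes unchanged from (S)-propylene oxide, and should give (3R). The step needs one carboxylation site and needs lactonisation to outrun E2 loss of the mesylate and intermolecular O-alkylation: the two free ring CH are equivalent by the mirror symmetry of the ring and the position between the oxygens is blocked by methyl, both phenol oxygens are meta to the side chain and cannot reach C3, and under CO2 the base is buffered as DBU-H+ salts while the carboxylation phase is run at 30 °C.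

Step 8
Reactants: 14 noreugenin (5,7-dihydroxy-2-methyl-4H-chromen-4-one)
Product: 15 eugenin (5-hydroxy-7-methoxy-2-methyl-4H-chromen-4-one)
Conditions: MeI (1.05 equiv), K2CO3 (1.1 equiv), acetone, reflux
Reagents that add atoms: iodomethane CI
Why: the 5-OH is hydrogen-bonded to the C4 carbonyl and far less acidic and nucleophilic than the 7-OH, so Williamson methylation should be selective for O7.

Step 9
Reactants: 15 eugenin
Product: 16 5-hydroxy-6-iodo-7-methoxy-2-methyl-4H-chromen-4-one
Conditions: benzyltrimethylammonium dichloroiodate (1.05 equiv), CaCO3, CH2Cl2/MeOH, rt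
Reagents that add atoms: benzyltrimethylammonium dichloroiodate C[N+](C)(C)Cc1ccccc1.Cl[I-]Cl
Why: electrophilic aromatic iodination with this reagent is directed to C6, ortho to the free chelated 5-OH, in 5-hydroxy-7-alkoxyflavones, and the 2-methylchromone should behave the same way.

Step 10
Reactants: 16 5-hydroxy-6-iodo-7-methoxy-2-methyl-4H-chromen-4-one
Product: 17 5-hydroxy-6-(hydroxymethyl)-7-methoxy-2-methyl-4H-chromen-4-one
Conditions: Bu3SnCH2OH (1.3 equiv), Pd(PPh3)4 (5 mol %), 1,4-dioxane, 90 °C
Reagents that add atoms: (tributylstannyl)methanol CCCC[Sn](CCCC)(CCCC)CO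
Why: Stille coupling transfers the hydroxymethyl group to the aryl iodide under neutral conditions that spare the free phenol and the base-sensitive pyrone ring.

Step 11
Reactants: 13 (3R)-6,8-dihydroxy-3,7-dimethylisochroman-1-one; 17 5-hydroxy-6-(hydroxymethyl)-7-methoxy-2-methyl-4H-chromen-4-one
Product: 19 (3R)-6,8-dihydroxy-5-[(5-hydroxy-7-methoxy-2-methyl-4-oxo-4H-chromen-6-yl)methyl]-3,7-dimethylisochroman-1-one, via quinone methide 18 (not isolated)
Conditions: TsOH·H2O (10 mol %), MeCN, 50 °C; 17 added slowly to 13 (1.5 equiv)
Reagents that add atoms: none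
Why: acid ionises the ortho-hydroxybenzyl alcohol to the o-quinone methide (reacting as its O-protonated form), which is trapped in a Friedel–Crafts-type alkylation by C5 of 13, the only unsubstituted ring carbon and ortho to the 6-OH and para to the 8-OH; C3 is not involved.

**Compound list**

1 | 2,6-dimethoxytoluene | COc1cccc(OC)c1C | starting material
2 | 2-(3,5-dimethoxy-4-methylphenyl)-4,4,5,5-tetramethyl-1,3,2-dioxaborolane | COc1cc(B2OC(C)(C)C(C)(C)O2)cc(OC)c1C | intermediate
3 | 5-bromo-1,3-dimethoxy-2-methylbenzene | COc1cc(Br)cc(OC)c1C | intermediate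
4 | 5-bromo-2-methylbenzene-1,3-diol | Cc1c(O)cc(Br)cc1O | intermediate
5 | 1,3-bis(benzyloxy)-5-bromo-2-methylbenzene | Cc1c(OCc2ccccc2)cc(Br)cc1OCc1ccccc1 | intermediate
6 | (S)-propylene oxide | C[C@H]1CO1 | starting material
7 | [3,5-bis(benzyloxy)-4-methylphenyl]magnesium bromide | Cc1c(OCc2ccccc2)cc([Mg]Br)cc1OCc1ccccc1 | intermediate
8 | (2S)-1-[3,5-bis(benzyloxy)-4-methylphenyl]propan-2-ol | C[C@H](O)Cc1cc(OCc2ccccc2)c(C)c(OCc2ccccc2)c1 | intermediate
9 | (2S)-1-[3,5-bis(benzyloxy)-4-methylphenyl]propan-2-yl methanesulfonate | C[C@H](OS(C)(=O)=O)Cc1cc(OCc2ccccc2)c(C)c(OCc2ccccc2)c1 | intermediate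
10 | (2S)-1-(3,5-dihydroxy-4-methylphenyl)propan-2-yl methanesulfonate | C[C@H](OS(C)(=O)=O)Cc1cc(O)c(C)c(O)c1 | intermediate
11 | carbon dioxide | O=C=O | starting material
12 | 2,4-dihydroxy-3-methyl-6-[(2S)-2-(methylsulfonyloxy)propyl]benzoic acid (present as its DBU salt) | C[C@H](OS(C)(=O)=O)Cc1cc(O)c(C)c(O)c1C(=O)O | intermediate
13 | (3R)-6,8-dihydroxy-3,7-dimethylisochroman-1-one | C[C@@H]1Cc2cc(O)c(C)c(O)c2C(=O)O1 | intermediate
14 | noreugenin (5,7-dihydroxy-2-methyl-4H-chromen-4-one) | Oc1cc2oc(C)cc(=O)c2c(O)c1 | starting material
15 | eugenin (5-hydroxy-7-methoxy-2-methyl-4H-chromen-4-one) | COc1cc2oc(C)cc(=O)c2c(O)c1 | intermediate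
16 | 5-hydroxy-6-iodo-7-methoxy-2-methyl-4H-chromen-4-one | COc1cc2oc(C)cc(=O)c2c(O)c1I | intermediate
17 | 5-hydroxy-6-(hydroxymethyl)-7-methoxy-2-methyl-4H-chromen-4-one | COc1cc2oc(C)cc(=O)c2c(O)c1CO | intermediate
18 | 7-methoxy-2-methyl-6-methylidene-4H-chromene-4,5(6H)-dione (o-quinone methide) | C=C1C(OC)=CC2=C(C1=O)C(=O)C=C(C)O2 | intermediate
19 | (3R)-6,8-dihydroxy-5-[(5-hydroxy-7-methoxy-2-methyl-4-oxo-4H-chromen-6-yl)methyl]-3,7-dimethylisochroman-1-one | COc1cc2oc(C)cc(=O)c2c(O)c1Cc1c(O)c(C)c(O)c2c1C[C@@H](C)OC2=O | target

**Step count and risks**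

Total steps: 11. Longest linear sequence: 8 (steps 1 to 7, then step 11).

Steps most likely to fail:

Step 7 (proposed new method). The risks are that base-induced elimination of the mesylate to the propenylarene, or intermolecular O-alkylation of a phenoxide, overtakes a slow C-carboxylation, or that the carboxylate salt precipitates before it can cyclise. The fallback uses known chemistry only and forms the lactone by acyl–oxygen closure with retention. It sets out from 5: the same Grignard/CuI opening, but of (R)-propylene oxide, should give (2R)-1-[3,5-bis(benzyloxy)-4-methylphenyl]propan-2-ol F1. Hydrogenolysis (H2, Pd/C, EtOAc) should give 5-[(2R)-2-hydroxypropyl]-2-methylbenzene-1,3-diol F2. A classical Kolbe–Schmitt carboxylation (KHCO3, CO2, DMF or glycerol, about 120 °C, as used for 5-alkylresorcinols) should give 2,4-dihydroxy-6-[(2R)-2-hydroxypropyl]-3-methylbenzoic acid F3. On acidification and brief warming with TsOH in toluene, F3 should close to the lactone without touching the C3–O bond, and the sequence comes back to the route at 13.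

Step 11. The risks are self-condensation of the benzylic electrophile with C8 of a second chromone molecule, and sluggish attack by the ester-deactivated ring of 13. The fallback changes the order of events so that the far more nucleophilic, ester-free resorcinol takes the electrophile first. It sets out from 10 and 17: acid-catalysed benzylation of 10 (used in excess; its two free ring positions are equivalent) should give (2S)-1-{3,5-dihydroxy-2-[(5-hydroxy-7-methoxy-2-methyl-4-oxo-4H-chromen-6-yl)methyl]-4-methylphenyl}propan-2-yl methanesulfonate F4. Treatment of F4 with CO2 and DBU as in step 7 should carboxylate the single remaining ring C–H to give 2,4-dihydroxy-5-[(5-hydroxy-7-methoxy-2-methyl-4-oxo-4H-chromen-6-yl)methyl]-3-methyl-6-[(2S)-2-(methylsulfonyloxy)propyl]benzoic acid F5. F5 should lactonise with inversion, and the sequence comes back to the route at 19. This fallback still depends on the step 7 chemistry working.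

Step 9. The risk is iodination at C8 (para to the 5-OH) or at C3 of the pyrone instead of C6, or double iodination. The fallback sets out from 15 and puts the carbon on C6 by a mechanism that can only deliver ortho to the phenol. Casnati–Skattebøl formylation (MgCl2, Et3N, paraformaldehyde, MeCN, reflux), in which the magnesium phenoxide of the 5-OH hands formaldehyde to its only free ortho carbon, should give 5-hydroxy-7-methoxy-2-methyl-4-oxo-4H-chromene-6-carbaldehyde F6. Reduction with NaBH4 (THF/MeOH, 0 °C) should give the benzylic alcohol, and the sequence comes back to the route at 17, bypassing steps 9 and 10.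

Further compounds
F1 | step 7 | (2R)-1-[3,5-bis(benzyloxy)-4-methylphenyl]propan-2-ol | C[C@@H](O)Cc1cc(OCc2ccccc2)c(C)c(OCc2ccccc2)c1
F2 | step 7 | 5-[(2R)-2-hydroxypropyl]-2-methylbenzene-1,3-diol | C[C@@H](O)Cc1cc(O)c(C)c(O)c1
F3 | step 7 | 2,4-dihydroxy-6-[(2R)-2-hydroxypropyl]-3-methylbenzoic acid | C[C@@H](O)Cc1cc(O)c(C)c(O)c1C(=O)O
F4 | step 11 | (2S)-1-{3,5-dihydroxy-2-[(5-hydroxy-7-methoxy-2-methyl-4-oxo-4H-chromen-6-yl)methyl]-4-methylphenyl}propan-2-yl methanesulfonate | C[C@H](OS(C)(=O)=O)Cc1cc(O)c(C)c(O)c1Cc1c(OC)cc2oc(C)cc(=O)c2c1O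
F5 | step 11 | 2,4-dihydroxy-5-[(5-hydroxy-7-methoxy-2-methyl-4-oxo-4H-chromen-6-yl)methyl]-3-methyl-6-[(2S)-2-(methylsulfonyloxy)propyl]benzoic acid | C[C@H](OS(C)(=O)=O)Cc1c(C(=O)O)c(O)c(C)c(O)c1Cc1c(OC)cc2oc(C)cc(=O)c2c1O
F6 | step 9 | 5-hydroxy-7-methoxy-2-methyl-4-oxo-4H-chromene-6-carbaldehyde | COc1cc2oc(C)cc(=O)c2c(O)c1C=O
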